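Look first at late times. Mono adduct stops falling at 77.7% in the north-west run and 61.7% in the south-west run, though triple product could still form from it. So take the ladder from the fastest rung down.

| setting | north-west | south-west | west | delta | eta |
|---|---|---|---|---|---|
| starting material | 0.10 M | 0.10 M | 0.10 M | 0.10 M | 0.10 M |
| partner | 0.17 M | 0.23 M | 0.40 M | 0.380 M | 0.150 M |
| remark | run made earlier | run made earlier | run made earlier |  |  |
| time |  |  |  | 2.5 h | 2.5 h |

| run | time / h | mono adduct / % | starting material / % |
|---|---|---|---|
| north-west | 0.200 | 78.4 | 14.9 |
| north-west | 0.417 | 82.4 | 4.3 |
| north-west | 0.667 | 80.8 | 2.8 |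
| north-west | 1.33 | 78.3 | 1.8 |
| north-west | 2.50 | 77.7 | 1.5 |
| south-west | 0.200 | 80.1 | 6.4 |
| south-west | 0.667 | 71.7 | 0.4 |
| south-west | 1.33 | 63.9 | 0.6 |
| south-west | 2.00 | 62.4 | 0.5 |
| south-west | 2.50 | 61.7 | 0.3 |
| west | 0.500 | 52.5 | 0 |
| west | 1.00 | 36.2 | 0.4 |
| west | 1.50 | 29.6 | 0 |
| west | 2.00 | 26.8 | 0 |
| west | 2.50 | 24.9 | 0.7 |

(readings scatter by 0.5 percentage points)

1. which of the two there is more of at the end, delta (mono adduct / triple product)
2. which of the two there is more of at the end, eta (mono adduct / triple product)
3. final mono adduct, as a percentage of the starting material charged, in delta
4. final mono adduct, as a percentage of the starting material charged, in eta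



Top rung: the first addition. It costs one equivalent of partner, and starting material is down to 0.4% by 0.667 h in the south-west run. Next rung: the drain of mono adduct, over about an hour. Take each fraction drained to cost two more equivalents on its way to triple product. Last rung: partner decays while the drain runs, and the drain stalls.

Now count turnovers. Assume partner is used up at the plateau. Let decay go with partner, and the drain with partner times mono adduct. Then partner beyond the first addition equals twice the fraction drained, plus a waste number times ln(mono fraction at the start over mono fraction at the end). Call this the waste number: equivalents lost to decay per e-fold of mono adduct. The runs give 1.26, 1.13 and 1.10. Take the mean, 1.16.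

The price of one more fraction drained is two plus the waste number over the mono fraction. Delta has 0.200 equivalents less than the west run, so price that at the west run's end: mono adduct 27.9%, triple product ahead. Eta has 0.200 less than the north-west run: mono adduct 83.4%, which stays ahead.

The forecast says triple product at 28% mono adduct for delta and mono adduct at 82% for eta, a little below my eta, and reads the stall as one “fits partner dying over time”.

The flask gives triple product in delta, with 28.0% mono adduct against 68.0% triple product, and mono adduct in eta, with 80.9% mono adduct against 12.7% triple product.

    starting material + partner → mono adduct + by-product (k = 100 M⁻¹ h⁻¹)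
    partner + mono adduct → bis adduct + by-product (k = 6.60 M⁻¹ h⁻¹)
    partner + bis adduct → triple product + by-product (k = 180 M⁻¹ h⁻¹)
    partner → decomposed reagent (k = 0.650 h⁻¹)
    partner + mono adduct → over-reaction product (k = 0.280 M⁻¹ h⁻¹)

In eta the first addition uses partner 15 times as fast as decay does at the start, but 0.42 times as fast at 2.50 h, when partner, the limiting reagent here, stands at 0.22% of its charge. With the waste number read from the runs, eta's price at its final mono adduct reckons to about 3.44 equivalents. Now take the neighbour with 0.025 M of starting material: scaled by that charge, the waste number from the runs reckons to 4.65, and the balance gives an estimate of 43.8% mono adduct. Computed, that flask holds 44.5% mono adduct and 51.6% triple product.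

(Readings and results come from a simulation from invented constants; scatter was added.)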